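The green run is the witness to what becomes of target once it is made: it has the charge of the blue run plus 0.150 M of target at the start.

| flask | starting material | catalyst | target | time |
|---|---|---|---|---|
| blue | 0.500 M | 0.00100 M |  |  |
| red | 0.200 M | 0.00100 M |  |  |
| teal | 0.250 M | 0.00100 M |  |  |
| green | 0.500 M | 0.00100 M | 0.150 M |  |
| ochre | 0.500 M | 0.00100 M |  | 26 min |

| run | time / min | [target] / M |
|---|---|---|
| blue run | 1.6 | 0.060 |
| blue run | 3.2 | 0.116 |
| blue run | 4.9 | 0.157 |
| blue run | 6.5 | 0.197 |
| blue run | 8.1 | 0.229 |
| blue run | 9.8 | 0.248 |
| blue run | 11 | 0.265 |
| blue run | 13 | 0.280 |
| red run | 1.6 | 0.036 |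
| red run | 3.2 | 0.059 |
| red run | 4.9 | 0.086 |
| red run | 6.5 | 0.101 |
| red run | 8.1 | 0.112 |
| red run | 9.8 | 0.123 |
| red run | 11 | 0.120 |
| red run | 13 | 0.128 |
| teal run | 1.6 | 0.038 |
| teal run | 3.2 | 0.074 |
| teal run | 4.9 | 0.096 |
| teal run | 6.5 | 0.116 |
| teal run | 8.1 | 0.136 |
| teal run | 9.8 | 0.149 |
| teal run | 11 | 0.150 |
| teal run | 13 | 0.149 |
| green run | 1.6 | 0.200 |
| green run | 3.2 | 0.245 |
| green run | 4.9 | 0.283 |
| green run | 6.5 | 0.321 |
| green run | 8.1 | 0.337 |
| green run | 9.8 | 0.350 |
| green run | 11 | 0.362 |
| green run | 13 | 0.368 |

(readings scatter by 0.003 M)

- apparent order in [starting material] of the starting rate, round the charge of the blue run (the rate where two percent of its starting material have turned into target) (one fixed amount of target, the same in the runs compared)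
- target in the ochre run at 26 min, as a share of the starting material charged

- Overall: starting material -> target, with catalyst as catalyst.
- Constant volume, constant temperature.
- The analysis sees a species whether free or bound.
- An order is taken over about fifteen percent of the charge, up and down.

Green minus blue cancels the making, provided that added target leaves the making unchanged, and what remains is the fate of the added target. At 13 min that gap reads 0.0880 M instead of 0.150 M. Taken as first order, this gives the loss constant, the chance per minute that one target molecule disappears, as 0.0410 /min, a reading good to about 0.00371 /min. At 9.8 min the same constant gives a gap of 0.100 M, and the readings give 0.102 M.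

The time scales form a ladder. On the lowest rung, charge over the mean rate up to the first reading gives 8.89 min in the red run and 13.3 min in the blue run. The teal run, with half the blue charge, reads 0.633 of the blue target at the first reading, an average order of 0.659 between those charges. On the next rung, the target lifetime of 24.4 min is longer than either emptying time, so target piles up first and its loss tells later. Summing the blue readings, 0.0941 M of target has been lost by 13 min. By this reckoning 0.126 M of starting material remains in the blue run at that time, so the flattening of the blue readings is not an end.

The ochre run repeats the blue charge, and 13.0 min remain after the last blue reading. A target molecule survives them with chance 0.587. A molecule of starting material, taken at the red rate per molecule up to the first reading, 0.112 /min, is target at the end of that time with chance 0.559. The reckoning here therefore commits to 46.9%. The forecast differs, giving 60.5% and an order of 0.47, and it reads the levelling as “a true equilibrium”.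

    catalyst + starting material ⇌ catalyst-substrate complex (213.6 /M/min, 42.12 /min)
    catalyst-substrate complex → target + catalyst (1836 /min)
    2 starting material ⇌ idle substrate dimer, settled at all times (3.510 /M)
    target → decomposed product (0.04080 /min)

The ochre run gives 48.9% at 26 min, which is 0.244 M, and the order is 0.64. A fit with the main steps alone forecasts 86.7% for this run, and one with the true steps 49.5%. In the green run, the added 0.150 M of target loses 0.00615 M/min at the constant read above; subtracted from the blue rate of 0.041 M/min, that gives 0.0349 M/min, and the green rate read where the same amount has been made is 0.035 M/min.

The earlier runs and the new flask are simulated with made-up constants; the scatter is artificial.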